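## The problem

The target (CNP0174688.1) is the 5-deoxy biflavanoid epimesquitol-(4β→6)-epioritin-4α-ol: C4 of an upper 3',4',7,8-tetrahydroxyflavan-3-ol is bonded to C6 of a lower 4',7,8-trihydroxyflavan-3,4-diol. Each ring C carries three contiguous stereocentres: (2R,3R,4S), 2,3-cis-3,4-trans, in the upper unit and (2R,3R,4R), all-cis, in the lower unit. The two triads are separated by the flat lower ring A, so neither can control the other and each unit needs its own source of absolute configuration. Within a unit relay is possible: upper C4 can steer a reagent to the opposite face of C3 and C3 can then fix C2; lower C2 can steer C3, and an axial oxygen at C3 can steer hydride to C4. The hard relationships are the two 2,3-cis pairs, because additions to a chromene C=C bond anti to an existing aryl group leave the new C3 oxygen trans to the C2 aryl group (lower unit) or the C2 aryl group cis to the C4 aryl group (upper unit). The lower benzylic C4 hydroxyl (para to O7, ortho to O1) ionises in acid and can be hydrogenolysed, the interflavan bond is acid-labile for the same reason, and the free catechol, pyrogallol-type and phenol rings are oxidised in base and air, so the last steps must be neutral. The lower ring A must be functionalised at C6 and not at C5. The enabling feature is that upper C4 bears two aryl groups, one of which (upper ring A) has O1 on the ortho carbon C8a: O1–C8a–C4a–C4 is the skeleton of an ortho-quinone methide, and its [4+2] union with a C3–C2 enol partner forms C3–C4 and O1–C2 and closes upper ring C.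

## Retrosynthesis

**Protecting groups (30 ⇒ 29 ⇒ 28).** Seven phenolic O–benzyl bonds are cut last and the two O–Si bonds of the lower diol just before. Benzyl ethers are preferred to methyl or acyl groups because hydrogenolysis is neutral. Silyl ethers are preferred to an acetal on the cis-diol because an acetal would have to leave under acid at the ionisable lower C4, whereas the silyl ethers survive the organolithium, Brønsted acid, osmium, hydride and Mitsunobu steps. 29 and 28 are lipophilic and not air-sensitive. The forward steps are asked only to spare the benzylic C4–OH and C2–O1 bonds.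

**Upper O1–C2 bond (28 ⇒ 27).** Ring C of the upper unit is opened at O1–C2. Any syn addition across a C2=C3 bond anti to the C4 aryl group would place the ring B aryl group cis to the C4 aryl group, which is the wrong C2 epimer; hydride addition to a C2 oxocarbenium ion has the same bias. An SN2 closure inverts a carbinol whose configuration can be set reliably, so the precursor is the phenol anti-diol 27. The forward Mitsunobu etherification must activate the benzylic hydroxyl and proceed with clean inversion.

**Upper C2 and C3 oxygenation (27 ⇒ 26 ⇒ 24).** The C2–H bond of 27 is cut back to ketone 26, and the C3–OH and C2=O of 26 are cut back to the enol ether double bond of 4H-chromene 24. C4 is the only stereocentre of 24 in the upper unit; it directs dihydroxylation to the opposite face (C3), and the C3 hydroxyl then directs a chelation-controlled reduction (C2). Two stereocentres and two oxygens are removed, and the forward steps need only substrate control.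

**Key disconnection (24 ⇒ 18 + 21).** C3–C4 and O1–C2 are cut in a retro-hetero-Diels–Alder sense, giving ortho-hydroxy diarylmethanol 18 (as its quinone methide 22) and silyl enol ether 21. The neighbouring cut, the interflavan C4–C6 bond through a flavan-4-yl cation, would need a lower 3,4-diol unit that is itself a C4 electrophile to act as a nucleophile at C6 and not at C5. Here the interflavan carbon–carbon bond is made beforehand as an ordinary carbonyl addition, and upper C4 becomes stereogenic under catalyst control. The precursors are far simpler: 21 is achiral and the carbinol centre of 18 needs no control. The forward reaction must ionise only the doubly benzylic carbinol, differentiate the faces of the methide, and end as the enol ether. A tert-butyldimethylsilyl enol ether is used with molecular sieves so that the water released does not hydrolyse the nucleophile.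

**Diarylmethanol (18 ⇒ 13 + 15).** The bond between the carbinol carbon and lower C6 is cut to aryl bromide 13 (as aryllithium 16) and salicylaldehyde 15 (as phenoxide 17). This polarity is chosen because bromine can be placed at the future C6 at the acetophenone stage, para to a free phenol, which removes the C5/C6 question. Using the phenoxide of 15 saves a protection and a deprotection.

**Lower stereotriad (13 ⇒ 12 ⇒ 10 ⇒ 9 ⇒ 7).** Dihydroxylation of a C3=C4 alkene would add anti to the 2-aryl group and give the 2,3-trans-3,4-cis isomer. The triad is therefore built by relay from C2: the O–Si bonds of 13 go back to diol 12, the C4–H bond of 12 to ketone 10, the inverted C3–O bond of 10 to trans-dihydroflavonol 9, and the C3–O bond of 9 to flavanone 7. Each forward step has one job: oxidation of the enol ether anti to the aryl group, SN2 inversion next to a carbonyl group, and hydride delivery anti to the then axial C3 oxygen.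

**Lower ring C and ring A (7 ⇒ 5 + 6; 5 ⇒ 3 ⇒ 2 ⇒ 1).** The C2–aryl bond of 7 is cut to chromone 5 and boronic acid 6, so that the only lower-unit stereocentre not set by relay comes from a catalytic asymmetric conjugate addition; cyclisation of a chalcone would set it less reliably. 5 is reached by one-carbon annulation of bromoacetophenone 3, 3 by bromination of 2 para to the free phenol, and 2 by selective dibenzylation of 1.

**Small partners (21 ⇒ 20 ⇒ 19; 15 ⇒ 14).** The O–Si bond of 21 is cut to ketone 20, and the benzyl ethers of 20 and 15 to the commercial phenols 19 and 14. In 14, as in 1, the hydroxyl ortho to the carbonyl group is hydrogen-bonded and stays free.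

## Roads not taken

**Alternative 1:** The lower ring A would be made by a Diels–Alder benzannulation. C5'–C6' and C4a'–C8a' (primes: lower unit) are cut, leading back to the tetra-oxygenated butadiene A2, which carries the finished benzylated upper unit on its terminal carbon, and to but-3-yn-2-one A3. Forward, A2 and A3 combine, the adduct loses silanol and aromatises to acetophenone A1. Its merits: the interflavan bond exists from the start as a bond from upper C4 to a vinyl carbon, so it can be made on a simple C4-functionalised flavan-3-ol where attack trans to the C3 oxygen is the natural outcome; no asymmetric catalysis or C2 inversion is needed in the upper unit; and the substitution pattern of the lower ring A is fixed by the cycloaddition. Its weak points: the ketene-acetal diene A2 is very labile and must be prepared on the complete upper unit; the regiochemistry rests on three oxygen donors that do not all push the same way; and A1 still lacks the whole lower ring C. The pyranone annulation, the C2 aryl group and the all-cis C2–C3–C4 triad would then be built linearly, in eight or more steps of basic, oxidising and reducing chemistry, on the most valuable intermediate, after a protecting-group exchange to free the phenol ortho to the acetyl group. This road is better for the upper stereotriad; the chosen plan sets against it convergence, since both halves are finished separately and no lower-unit stereocentre is made on the dimer.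

**Alternative 2:** Upper ring C would arise by ring expansion of a 2,3-dihydrobenzofuran. O1–C2 and the C3–O(acetyl) bond are cut, with the O1–C3 bond of dihydrobenzofuran carbinol A5 present instead. Forward, the side-chain carbinol of A5 is triflated in the presence of a hindered pyridine base, the ring oxygen displaces the triflate at C2 to give an oxiranium ion, and external acetate opens it at C3 to give the 3-O-acetyl chroman A4. Its merits: two consecutive inversions are stereospecific, the 2,3-cis relationship and a differentiated C3 oxygen appear in one step, and no choice between two free hydroxyls is involved; in this respect it is more secure than the Mitsunobu closure of 27. Its weak points: the three stereocentres are only moved into A5, a 3-aryl dihydrobenzofuran bearing the bulky lower unit, for which no shorter asymmetric entry is evident. Acetate can also attack the benzylic C2 of the oxiranium ion, so ring B must be deactivated as a bis-pivalate and deprotected separately at the end. The acetonide on the lower diol would have to come off under acid at the ionisable C4. The chosen plan sets against the better C2/C3 stereospecificity a catalytic asymmetric union of two simple partners and a single, neutral deprotection scheme.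

**Alternative 3:** Upper ring C would be closed by an epoxide–arene cyclisation. The C4–C4a bond is cut, leading to trans-epoxide A7, in which C2 already carries the ring A aryl ether. Forward, Sc(OTf)3 or a fluorinated alcohol solvent opens the epoxide at the benzylic C4, the aryl ether ring attacks through the carbon ortho to oxygen, and the C3 hydroxyl is released, giving A6, which is identical with 28. Its merits: it reaches 28 in one step after the fragments are joined, where the chosen route needs four (steps 13–16); C2 is never inverted; and the 3,4-trans product is the naturally favoured one. On step count after fragment union it is the better road. Its weak points: C4 is benzylic to the very electron-rich lower ring, so opening is SN1-like and the C4 configuration rests on the facial preference of the closure, not on inversion; hydride shift to a ketone competes. A7 also needs an enantiopure allylic aryl ether at C2, made by etherification of a doubly activated allylic benzylic alcohol that is prone to ionisation and allylic transposition, followed by acyclic, reagent-controlled epoxidation. The chosen plan sets against the shorter end game a catalyst-controlled C4, cyclic substrate control for C3 and C2, and precursors (18, 21) that contain no stereochemical problem.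

Key step: step 13

Remark on the chemistry (assumption): the absolute sense of induction of the pyridine-oxazoline ligand in step 4 and of the phosphoric acid in step 13 is taken to follow the usual models for these catalysts; should either prove opposite, the antipodal ligand or acid is used and nothing else changes.

Abbreviation used in names: Ar(L) = (2R,3S,4R)-7,8-bis(benzyloxy)-2-[4-(benzyloxy)phenyl]-3,4-bis(tert-butyldimethylsilyloxy)chroman-6-yl, the all-cis lower unit of 13 without its bromine (2-aryl, 3-O and 4-O on one face). CIP descriptors at lower C3 and upper C4 change with the protecting groups while the geometry stays that of 30.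

Step 1
Reactants: 1 2',3',4'-trihydroxyacetophenone (gallacetophenone)
Product: 2 3',4'-bis(benzyloxy)-2'-hydroxyacetophenone
Conditions: BnBr (2.1 equiv), K2CO3, acetone, reflux
Reagents that add atoms: benzyl bromide, BrCc1ccccc1
Why: Williamson etherification; the 2'-hydroxyl is hydrogen-bonded to the acetyl group and is the least acidic and least nucleophilic, so two equivalents of halide should take only the 4'- and 3'-hydroxyls.

Step 2
Reactants: 2 3',4'-bis(benzyloxy)-2'-hydroxyacetophenone
Product: 3 3',4'-bis(benzyloxy)-5'-bromo-2'-hydroxyacetophenone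
Conditions: NBS, MeCN, 0 °C → rt
Reagents that add atoms: N-bromosuccinimide, O=C1CCC(=O)N1Br
Why: Electrophilic aromatic bromination; the free phenol directs para (C5', also ortho to the 4'-benzyloxy group), while C6' is deactivated by the ortho acetyl group. C5' becomes C6 of the lower unit, so the C5/C6 question is settled here.

Step 3
Reactants: 3 3',4'-bis(benzyloxy)-5'-bromo-2'-hydroxyacetophenone
Product: 5 7,8-bis(benzyloxy)-6-bromo-4H-chromen-4-one, via enaminone 4 (not isolated)
Conditions: Me2NCH(OMe)2, PhMe, 100 °C; then conc. HCl, CH2Cl2, rt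
Reagents that add atoms: N,N-dimethylformamide dimethyl acetal, COC(OC)N(C)C
Why: Enaminone formation at the methyl ketone followed by acid-mediated addition of the phenol and loss of dimethylamine is the standard chromone synthesis; the amide acetal supplies C2.

Step 4
Reactants: 5 7,8-bis(benzyloxy)-6-bromo-4H-chromen-4-one; 6 4-(benzyloxy)phenylboronic acid
Product: 7 (2S)-7,8-bis(benzyloxy)-2-[4-(benzyloxy)phenyl]-6-bromochroman-4-one
Conditions: Pd(OCOCF3)2 (5 mol %), (R)-t-BuPyOx (6 mol %), NH4PF6 (30 mol %), H2O (5 equiv), ClCH2CH2Cl, 60 °C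
Reagents that add atoms: none
Why: Palladium-catalysed asymmetric conjugate addition of an arylboronic acid to a chromone; the pyridine-oxazoline ligand on the arylpalladium species selects the face of C2. The cycle stays at divalent palladium, so the aryl bromide is not consumed by oxidative addition, and the near-neutral medium avoids ring opening of the flavanone.

Step 5
Reactants: 7 (2S)-7,8-bis(benzyloxy)-2-[4-(benzyloxy)phenyl]-6-bromochroman-4-one
Product: 9 (2R,3R)-7,8-bis(benzyloxy)-2-[4-(benzyloxy)phenyl]-6-bromo-3-hydroxychroman-4-one (2,3-trans), via trimethylsilyl enol ether 8 (not isolated)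
Conditions: TMSOTf, Et3N, CH2Cl2, 0 °C; then DMDO, acetone/CH2Cl2, −40 → 0 °C; then citric acid, MeOH/H2O
Reagents that add atoms: dimethyldioxirane, CC1(C)OO1
Why: Rubottom oxidation; soft enolisation leaves C2 untouched, and the dioxirane epoxidises the C3=C4 enol ether anti to the 2-aryl group, so the C3 hydroxyl should be trans to it, which is also the more stable isomer. The electron-rich enol ether reacts far faster than the benzyl ethers or the arenes.

Step 6
Reactants: 9 (2R,3R)-7,8-bis(benzyloxy)-2-[4-(benzyloxy)phenyl]-6-bromo-3-hydroxychroman-4-one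
Product: 10 (2R,3S)-7,8-bis(benzyloxy)-2-[4-(benzyloxy)phenyl]-6-bromo-4-oxochroman-3-yl 4-nitrobenzoate (2,3-cis)
Conditions: 4-O2NC6H4CO2H, PPh3, DIAD, THF, 0 °C → rt
Reagents that add atoms: 4-nitrobenzoic acid, O=C(O)c1ccc([N+](=O)[O-])cc1
Why: Mitsunobu inversion; SN2 displacement of the alkoxyphosphonium group is accelerated by the adjacent carbonyl and places the ester axial and cis to the aryl group. In the trans-diequatorial substrate no C2 hydrogen is anti-periplanar to the leaving group, which disfavours elimination to the flavone.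

Step 7
Reactants: 10 (2R,3S)-7,8-bis(benzyloxy)-2-[4-(benzyloxy)phenyl]-6-bromo-4-oxochroman-3-yl 4-nitrobenzoate
Product: 12 (2R,3R,4R)-7,8-bis(benzyloxy)-2-[4-(benzyloxy)phenyl]-6-bromochromane-3,4-diol (all-cis), via hydroxy nitrobenzoate 11 (not isolated)
Conditions: NaBH4, THF/MeOH, −20 → 0 °C; then K2CO3, MeOH, rt
Reagents that add atoms: none
Why: Borohydride reduction; hydride should attack C4 anti to the axial C3–O bond (Felkin–Anh and steric control agree), giving the equatorial C4 hydroxyl cis to the C3 oxygen, as known for 2,3-cis-3-oxygenated flavanones. Methanolysis of the activated ester in the same flask frees the diol.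

Step 8
Reactants: 12 (2R,3R,4R)-7,8-bis(benzyloxy)-2-[4-(benzyloxy)phenyl]-6-bromochromane-3,4-diol
Product: 13 (2R,3S,4R)-7,8-bis(benzyloxy)-2-[4-(benzyloxy)phenyl]-6-bromo-3,4-bis(tert-butyldimethylsilyloxy)chromane (all-cis)
Conditions: TBSOTf, 2,6-lutidine, CH2Cl2, 0 °C → rt
Reagents that add atoms: tert-butyldimethylsilyl trifluoromethanesulfonate, CC(C)(C)[Si](C)(C)OS(=O)(=O)C(F)(F)F
Why: Silylation with the triflate and a hindered base is the standard way to cap both hydroxyls of a hindered cis-diol; the base keeps the medium non-acidic at the benzylic C4.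

Step 9
Reactants: 14 2,3,4-trihydroxybenzaldehyde
Product: 15 3,4-bis(benzyloxy)-2-hydroxybenzaldehyde
Conditions: BnBr (2.1 equiv), K2CO3, acetone, reflux
Reagents that add atoms: benzyl bromide, BrCc1ccccc1
Why: Williamson etherification, selective as in step 1 because the 2-hydroxyl is hydrogen-bonded to the formyl group.

Step 10
Reactants: 13 (2R,3S,4R)-7,8-bis(benzyloxy)-2-[4-(benzyloxy)phenyl]-6-bromo-3,4-bis(tert-butyldimethylsilyloxy)chromane; 15 3,4-bis(benzyloxy)-2-hydroxybenzaldehyde
Product: 18 [3,4-bis(benzyloxy)-2-hydroxyphenyl][Ar(L)]methanol (both carbinol epimers), via 6-lithio chroman 16 (not isolated), via sodium 2,3-bis(benzyloxy)-6-formylphenoxide 17 (not isolated)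
Conditions: 13, n-BuLi, THF, −78 °C; 15, NaH, THF, 0 °C; combine at −78 → −20 °C; aq. NH4Cl
Reagents that add atoms: none
Why: Bromine–lithium exchange followed by addition of the aryllithium to the aldehyde, whose phenol is masked as its phenoxide so that no organolithium is wasted. The new carbinol centre is uncontrolled and needs no control because it becomes trigonal in step 13; 18 should be handled on base-washed silica because it dehydrates easily.

Step 11
Reactants: 19 3',4'-dihydroxyacetophenone
Product: 20 3',4'-bis(benzyloxy)acetophenone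
Conditions: BnBr (2.5 equiv), K2CO3, DMF, 60 °C
Reagents that add atoms: benzyl bromide, BrCc1ccccc1
Why: Exhaustive Williamson etherification of a catechol.

Step 12
Reactants: 20 3',4'-bis(benzyloxy)acetophenone
Product: 21 {1-[3,4-bis(benzyloxy)phenyl]ethenyloxy}(tert-butyl)dimethylsilane
Conditions: TBSOTf, Et3N, CH2Cl2, 0 °C
Reagents that add atoms: tert-butyldimethylsilyl trifluoromethanesulfonate, CC(C)(C)[Si](C)(C)OS(=O)(=O)C(F)(F)F
Why: Soft enolisation and O-silylation of a methyl ketone; the tert-butyldimethylsilyl enol ether is far more stable to adventitious acid and water than the trimethylsilyl analogue.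

Step 13
Reactants: 18 [3,4-bis(benzyloxy)-2-hydroxyphenyl][Ar(L)]methanol; 21 {1-[3,4-bis(benzyloxy)phenyl]ethenyloxy}(tert-butyl)dimethylsilane
Product: 24 (4R)-7,8-bis(benzyloxy)-2-[3,4-bis(benzyloxy)phenyl]-4-Ar(L)-4H-chromene (C4 arranged as upper C4 of 30), via ortho-quinone methide 22 (not isolated), via 2-silyloxy ketal 23 (not isolated)
Conditions: (R)-TRIP [3,3'-bis(2,4,6-triisopropylphenyl)-1,1'-binaphthyl-2,2'-diyl hydrogen phosphate] (10 mol %), 21 (3 equiv), 5 Å MS, PhMe, −30 °C → rt
Reagents that add atoms: none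
Why: The acid protonates the doubly benzylic carbinol of 18, and dehydration gives ortho-quinone methide 22, which stays hydrogen-bonded through its carbonyl oxygen to the chiral phosphate. The CH2 terminus of 21 attacks the methide carbon (C3–C4) and the quinone oxygen closes on the developing silyloxycarbenium carbon (O1–C2) in a concerted, strongly asynchronous inverse-electron-demand hetero-Diels–Alder reaction, so ring C is closed in a [4+2] mode (in the stepwise limit, a 6-endo capture of the oxocarbenium ion by the phenol oxygen). The mixed silyl ketal 23 ionises under the same acid to the aryl-stabilised oxocarbenium ion and loses H3 and silanol to give the conjugated enol ether 24. The closest known reaction type is the chiral phosphoric acid-catalysed [4+2] cycloaddition of ortho-quinone methides, generated in situ from ortho-hydroxybenzhydrols, with enol ethers and enamides to give 4-aryl chromans and 4H-chromenes. The only new stereocentre, C4, is set by the catalyst, whose 2,4,6-triisopropylphenyl groups shield one face of the bound methide; the lower-unit stereocentres are too remote to interfere. The step needs chemoselective ionisation of the carbinol over the lower C4 silyl ether, secured by two electron-rich aryl groups and the ortho hydroxyl on the same carbon; a single quinone methide, secured by there being only one free phenol; and carbon attack through the unsubstituted terminus of the enol ether, secured by its polarity. The robust silyl group, the excess of 21 and the molecular sieves keep the water released from hydrolysing the nucleophile.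

Step 14
Reactants: 24 (4R)-7,8-bis(benzyloxy)-2-[3,4-bis(benzyloxy)phenyl]-4-Ar(L)-4H-chromene
Product: 26 (2R,3R)-1-[3,4-bis(benzyloxy)phenyl]-3-[3,4-bis(benzyloxy)-2-hydroxyphenyl]-2-hydroxy-3-Ar(L)-propan-1-one, via cyclic hemiketal diol 25 (not isolated)
Conditions: OsO4 (5 mol %), NMO, acetone/H2O, 0 °C → rt
Reagents that add atoms: N-methylmorpholine N-oxide, C[N+]1([O-])CCOCC1; water, O
Why: Osmium-catalysed dihydroxylation of an enol ether; the reagent adds to C2=C3 on the face opposite the pseudo-axial C4 aryl group, and the 2-hydroxy hemiketal opens to the phenol and the aryl ketone. The C3 hydroxyl is thus trans to Ar(L), as in the target; this avoids a free enol-ether epoxide that could rearrange by hydride shift.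

Step 15
Reactants: 26 (2R,3R)-1-[3,4-bis(benzyloxy)phenyl]-3-[3,4-bis(benzyloxy)-2-hydroxyphenyl]-2-hydroxy-3-Ar(L)-propan-1-one
Product: 27 (1S,2R,3R)-1-[3,4-bis(benzyloxy)phenyl]-3-[3,4-bis(benzyloxy)-2-hydroxyphenyl]-3-Ar(L)-propane-1,2-diol (1,2-anti)
Conditions: Zn(BH4)2, Et2O/CH2Cl2, −20 → 0 °C
Reagents that add atoms: none
Why: Chelation-controlled reduction of an α-hydroxy ketone (Cram chelate model); zinc bridges the carbonyl and the α-oxygen and hydride enters from the face away from the diarylmethyl group, which should give the anti-1,2-diol.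

Step 16
Reactants: 27 (1S,2R,3R)-1-[3,4-bis(benzyloxy)phenyl]-3-[3,4-bis(benzyloxy)-2-hydroxyphenyl]-3-Ar(L)-propane-1,2-diol
Product: 28 (2R,3R,4R)-7,8-bis(benzyloxy)-2-[3,4-bis(benzyloxy)phenyl]-4-Ar(L)-chroman-3-ol (2,3-cis-3,4-trans; hepta-O-benzyl bis-O-silyl ether of 30)
Conditions: PPh3, DIAD, THF, 0 °C → rt
Reagents that add atoms: none
Why: Intramolecular Mitsunobu etherification, known for phenolic 1,3-diarylpropane-1,2-diols; the phenol is the only acidic partner and attacks the activated benzylic carbinol in a 6-exo-tet SN2 closure with inversion, turning the anti-diol into the 2,3-cis chroman. Closure at the C3 hydroxyl (five-membered ring) is disfavoured because that carbon is not benzylic and is flanked by the diarylmethyl group.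

Step 17
Reactants: 28 (2R,3R,4R)-7,8-bis(benzyloxy)-2-[3,4-bis(benzyloxy)phenyl]-4-Ar(L)-chroman-3-ol
Product: 29 hepta-O-benzyl ether of 30 (all seven phenols benzylated; upper 3-OH and lower 3-OH and 4-OH free; configurations as in 30)
Conditions: TBAF, THF, rt → 40 °C
Reagents that add atoms: none
Why: Fluoride cleavage of the two secondary silyl ethers; no phenol is free at this stage, so the basic fluoride source does no harm, and the benzylic C4 oxygen is released without acid.

Step 18
Reactants: 29 hepta-O-benzyl ether of 30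
Product: 30 (2R,3R,4R)-6-[(2R,3R,4S)-2-(3,4-dihydroxyphenyl)-3,7,8-trihydroxychroman-4-yl]-2-(4-hydroxyphenyl)chromane-3,4,7,8-tetrol
Conditions: H2 (1 atm), Pd(OH)2/C, THF/MeOH, rt
Reagents that add atoms: none
Why: Hydrogenolysis of aryl benzyl ethers under neutral conditions; phenoxide-type O–CH2Ph bonds cleave much faster than the benzylic C4–OH and C2–O1 bonds in the absence of acid, and filtration under argon should give the polyphenol without exposure to base.

Compound list
1 | 2',3',4'-trihydroxyacetophenone (gallacetophenone) | CC(=O)c1ccc(O)c(O)c1O | starting material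
2 | 3',4'-bis(benzyloxy)-2'-hydroxyacetophenone | CC(=O)c1ccc(OCc2ccccc2)c(OCc2ccccc2)c1O | intermediate
3 | 3',4'-bis(benzyloxy)-5'-bromo-2'-hydroxyacetophenone | CC(=O)c1cc(Br)c(OCc2ccccc2)c(OCc2ccccc2)c1O | intermediate
4 | (E)-1-[3,4-bis(benzyloxy)-5-bromo-2-hydroxyphenyl]-3-(dimethylamino)prop-2-en-1-one | CN(C)/C=C/C(=O)c1cc(Br)c(OCc2ccccc2)c(OCc2ccccc2)c1O | intermediate
5 | 7,8-bis(benzyloxy)-6-bromo-4H-chromen-4-one | O=c1ccoc2c(OCc3ccccc3)c(OCc3ccccc3)c(Br)cc12 | intermediate
6 | 4-(benzyloxy)phenylboronic acid | OB(O)c1ccc(OCc2ccccc2)cc1 | starting material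
7 | (2S)-7,8-bis(benzyloxy)-2-[4-(benzyloxy)phenyl]-6-bromochroman-4-one | c1ccccc1COc1ccc([C@H]2Oc3c(cc(Br)c(OCc4ccccc4)c3OCc3ccccc3)C(=O)C2)cc1 | intermediate
8 | (2S)-7,8-bis(benzyloxy)-2-[4-(benzyloxy)phenyl]-6-bromo-4-(trimethylsilyloxy)-2H-chromene | c1ccccc1COc1ccc([C@H]2Oc3c(cc(Br)c(OCc4ccccc4)c3OCc3ccccc3)C(O[Si](C)(C)C)=C2)cc1 | intermediate
9 | (2R,3R)-7,8-bis(benzyloxy)-2-[4-(benzyloxy)phenyl]-6-bromo-3-hydroxychroman-4-one (2,3-trans) | c1ccccc1COc1ccc([C@H]2Oc3c(cc(Br)c(OCc4ccccc4)c3OCc3ccccc3)C(=O)[C@@H]2O)cc1 | intermediate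
10 | (2R,3S)-7,8-bis(benzyloxy)-2-[4-(benzyloxy)phenyl]-6-bromo-4-oxochroman-3-yl 4-nitrobenzoate (2,3-cis) | c1ccccc1COc1ccc([C@H]2Oc3c(cc(Br)c(OCc4ccccc4)c3OCc3ccccc3)C(=O)[C@H]2OC(=O)c2ccc([N+](=O)[O-])cc2)cc1 | intermediate
11 | (2R,3R,4R)-7,8-bis(benzyloxy)-2-[4-(benzyloxy)phenyl]-6-bromo-4-hydroxychroman-3-yl 4-nitrobenzoate (all-cis) | c1ccccc1COc1ccc([C@H]2Oc3c(cc(Br)c(OCc4ccccc4)c3OCc3ccccc3)[C@@H](O)[C@H]2OC(=O)c2ccc([N+](=O)[O-])cc2)cc1 | intermediate
12 | (2R,3R,4R)-7,8-bis(benzyloxy)-2-[4-(benzyloxy)phenyl]-6-bromochromane-3,4-diol (all-cis) | c1ccccc1COc1ccc([C@H]2Oc3c(cc(Br)c(OCc4ccccc4)c3OCc3ccccc3)[C@@H](O)[C@H]2O)cc1 | intermediate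
13 | (2R,3S,4R)-7,8-bis(benzyloxy)-2-[4-(benzyloxy)phenyl]-6-bromo-3,4-bis(tert-butyldimethylsilyloxy)chromane (all-cis) | c1ccccc1COc1ccc([C@H]2Oc3c(cc(Br)c(OCc4ccccc4)c3OCc3ccccc3)[C@@H](O[Si](C)(C)C(C)(C)C)[C@H]2O[Si](C)(C)C(C)(C)C)cc1 | intermediate
14 | 2,3,4-trihydroxybenzaldehyde | O=Cc1ccc(O)c(O)c1O | starting material
15 | 3,4-bis(benzyloxy)-2-hydroxybenzaldehyde | O=Cc1ccc(OCc2ccccc2)c(OCc2ccccc2)c1O | intermediate
16 | (2R,3S,4R)-7,8-bis(benzyloxy)-2-[4-(benzyloxy)phenyl]-3,4-bis(tert-butyldimethylsilyloxy)-6-lithiochromane | c1ccccc1COc1ccc([C@H]2Oc3c(cc([Li])c(OCc4ccccc4)c3OCc3ccccc3)[C@@H](O[Si](C)(C)C(C)(C)C)[C@H]2O[Si](C)(C)C(C)(C)C)cc1 | intermediate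
17 | sodium 2,3-bis(benzyloxy)-6-formylphenoxide | [Na+].[O-]c1c(C=O)ccc(OCc2ccccc2)c1OCc1ccccc1 | intermediate
18 | [3,4-bis(benzyloxy)-2-hydroxyphenyl][Ar(L)]methanol (both carbinol epimers) | c1ccccc1COc1ccc([C@H]2Oc3c(cc(C(O)c5ccc(OCc6ccccc6)c(OCc6ccccc6)c5O)c(OCc4ccccc4)c3OCc3ccccc3)[C@@H](O[Si](C)(C)C(C)(C)C)[C@H]2O[Si](C)(C)C(C)(C)C)cc1 | intermediate
19 | 3',4'-dihydroxyacetophenone | CC(=O)c1ccc(O)c(O)c1 | starting material
20 | 3',4'-bis(benzyloxy)acetophenone | CC(=O)c1ccc(OCc2ccccc2)c(OCc2ccccc2)c1 | intermediate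
21 | {1-[3,4-bis(benzyloxy)phenyl]ethenyloxy}(tert-butyl)dimethylsilane | C=C(O[Si](C)(C)C(C)(C)C)c1ccc(OCc2ccccc2)c(OCc2ccccc2)c1 | intermediate
22 | 2,3-bis(benzyloxy)-6-[Ar(L)-methylidene]cyclohexa-2,4-dien-1-one (ortho-quinone methide) | c1ccccc1COc1ccc([C@H]2Oc3c(cc(C=C5C=CC(OCc6ccccc6)=C(OCc6ccccc6)C5=O)c(OCc4ccccc4)c3OCc3ccccc3)[C@@H](O[Si](C)(C)C(C)(C)C)[C@H]2O[Si](C)(C)C(C)(C)C)cc1 | intermediate
23 | 7,8-bis(benzyloxy)-2-[3,4-bis(benzyloxy)phenyl]-2-(tert-butyldimethylsilyloxy)-4-Ar(L)-chromane (C4 as in 24; both C2 epimers) | c1ccccc1COc1ccc([C@H]2Oc3c(cc([C@H]4c5ccc(OCc6ccccc6)c(OCc6ccccc6)c5OC(O[Si](C)(C)C(C)(C)C)(c5ccc(OCc6ccccc6)c(OCc6ccccc6)c5)C4)c(OCc4ccccc4)c3OCc3ccccc3)[C@@H](O[Si](C)(C)C(C)(C)C)[C@H]2O[Si](C)(C)C(C)(C)C)cc1 | intermediate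
24 | (4R)-7,8-bis(benzyloxy)-2-[3,4-bis(benzyloxy)phenyl]-4-Ar(L)-4H-chromene (C4 arranged as upper C4 of 30) | c1ccccc1COc1ccc([C@H]2Oc3c(cc([C@H]4c5ccc(OCc6ccccc6)c(OCc6ccccc6)c5OC(c5ccc(OCc6ccccc6)c(OCc6ccccc6)c5)=C4)c(OCc4ccccc4)c3OCc3ccccc3)[C@@H](O[Si](C)(C)C(C)(C)C)[C@H]2O[Si](C)(C)C(C)(C)C)cc1 | intermediate
25 | 7,8-bis(benzyloxy)-2-[3,4-bis(benzyloxy)phenyl]-4-Ar(L)-chromane-2,3-diol (2,3-cis-diol, both hydroxyls trans to Ar(L); C4 as in 24) | c1ccccc1COc1ccc([C@H]2Oc3c(cc([C@H]4c5ccc(OCc6ccccc6)c(OCc6ccccc6)c5O[C@@](O)(c5ccc(OCc6ccccc6)c(OCc6ccccc6)c5)[C@@H]4O)c(OCc4ccccc4)c3OCc3ccccc3)[C@@H](O[Si](C)(C)C(C)(C)C)[C@H]2O[Si](C)(C)C(C)(C)C)cc1 | intermediate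
26 | (2R,3R)-1-[3,4-bis(benzyloxy)phenyl]-3-[3,4-bis(benzyloxy)-2-hydroxyphenyl]-2-hydroxy-3-Ar(L)-propan-1-one | c1ccccc1COc1ccc([C@H]2Oc3c(cc([C@@H](c5ccc(OCc6ccccc6)c(OCc6ccccc6)c5O)[C@@H](O)C(=O)c5ccc(OCc6ccccc6)c(OCc6ccccc6)c5)c(OCc4ccccc4)c3OCc3ccccc3)[C@@H](O[Si](C)(C)C(C)(C)C)[C@H]2O[Si](C)(C)C(C)(C)C)cc1 | intermediate
27 | (1S,2R,3R)-1-[3,4-bis(benzyloxy)phenyl]-3-[3,4-bis(benzyloxy)-2-hydroxyphenyl]-3-Ar(L)-propane-1,2-diol (1,2-anti) | c1ccccc1COc1ccc([C@H]2Oc3c(cc([C@@H](c5ccc(OCc6ccccc6)c(OCc6ccccc6)c5O)[C@@H](O)[C@@H](O)c5ccc(OCc6ccccc6)c(OCc6ccccc6)c5)c(OCc4ccccc4)c3OCc3ccccc3)[C@@H](O[Si](C)(C)C(C)(C)C)[C@H]2O[Si](C)(C)C(C)(C)C)cc1 | intermediate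
28 | (2R,3R,4R)-7,8-bis(benzyloxy)-2-[3,4-bis(benzyloxy)phenyl]-4-Ar(L)-chroman-3-ol (2,3-cis-3,4-trans; hepta-O-benzyl bis-O-silyl ether of 30) | c1ccccc1COc1ccc([C@H]2Oc3c(cc([C@H]4c5ccc(OCc6ccccc6)c(OCc6ccccc6)c5O[C@H](c5ccc(OCc6ccccc6)c(OCc6ccccc6)c5)[C@@H]4O)c(OCc4ccccc4)c3OCc3ccccc3)[C@@H](O[Si](C)(C)C(C)(C)C)[C@H]2O[Si](C)(C)C(C)(C)C)cc1 | intermediate
29 | hepta-O-benzyl ether of 30 (upper 3-OH, lower 3-OH and 4-OH free; configurations as in 30) | c1ccccc1COc1ccc([C@H]2Oc3c(cc([C@H]4c5ccc(OCc6ccccc6)c(OCc6ccccc6)c5O[C@H](c5ccc(OCc6ccccc6)c(OCc6ccccc6)c5)[C@@H]4O)c(OCc4ccccc4)c3OCc3ccccc3)[C@@H](O)[C@H]2O)cc1 | intermediate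
30 | (2R,3R,4R)-6-[(2R,3R,4S)-2-(3,4-dihydroxyphenyl)-3,7,8-trihydroxychroman-4-yl]-2-(4-hydroxyphenyl)chromane-3,4,7,8-tetrol (epimesquitol-(4β→6)-epioritin-4α-ol) | Oc1ccc([C@H]2Oc3c(cc([C@H]4c5ccc(O)c(O)c5O[C@H](c5ccc(O)c(O)c5)[C@@H]4O)c(O)c3O)[C@@H](O)[C@H]2O)cc1 | target

Total step count: 18. Longest linear sequence: 15 steps (steps 1–8, 10, 13–18); steps 9 and 11–12 are short side branches.

Steps least certain to work

Step 13 (key step). The most likely failure is poor discrimination of the methide faces, because the silyl enol ether has no N–H or O–H to bind the phosphoryl oxygen and is held less tightly than the quinone methide. Hydrolysis of the enol ether by the water released, and addition of the product enol ether to a second quinone methide, are further risks. The fallback changes the two-carbon partner to one with two-point binding; it sets out from 20 (and 18) and returns at 24. Ketone 20 is converted with hydroxylamine hydrochloride and pyridine into 1-[3,4-bis(benzyloxy)phenyl]ethanone oxime F1. Reductive acetylation (Fe powder, Ac2O, AcOH, PhMe) gives N-{1-[3,4-bis(benzyloxy)phenyl]ethenyl}acetamide F2. The analogous phosphoric acid-catalysed reaction of 18 with F2 (TRIP, enantiomer delivering the (4R) product with this partner) gives the 2-acetamido chromane F3, from which a trace of camphorsulfonic acid expels acetamide to give 24.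

Step 16. The activated, electron-rich benzylic carbinol may ionise before the phenol attacks, which would erode inversion and lead to the 2,3-trans chroman. Activation of the C3 hydroxyl, leading to five-membered ring closure or epoxide formation, is the second risk. The fallback ties up both hydroxyls; it sets out from 27 and returns at 28. Triethyl orthoformate and PPTS convert 27 into the cyclic orthoformate F4. On warming this ionises to a 1,3-dioxolan-2-ylium ion, which the phenol opens at the benzylic carbon with inversion to give the 3-O-formyl chroman F5. K2CO3 in MeOH then gives 28.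

Step 6. Displacement at the hindered C3 next to the carbonyl may be slow, and the product ester may epimerise by enolisation to the more stable 2,3-trans ester. The fallback inverts C3 by oxidation and reduction between two substituents on the same face; it sets out from 7 and returns at 12. NaBH4 gives the 2,4-cis flavan-4-ol F6 and the Burgess reagent dehydrates it to the 2H-chromene F7. 3-Chloroperbenzoic acid epoxidises F7 anti to the aryl group, and the epoxide is opened in situ at C4 by 3-chlorobenzoate to give the 2,3-trans-3,4-trans hydroxy ester F8 (4-O cis to the aryl group). Dess–Martin periodinane gives the 3-ketone F9, and LiB(s-Bu)3H attacks anti to both flanking substituents to give the all-cis hydroxy ester F10. K2CO3 in MeOH then gives 12.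

Step 18. Over-reduction is the risk: hydrogenolysis of the lower benzylic C4–OH, which is activated by the para oxygen, while seven benzyl ethers are being removed. The fallback reverses the order of deprotection; it sets out from 28 and returns at 30. Hydrogenolysis of 28 (H2, Pd(OH)2/C) with both silyl ethers in place, the bulky silyloxy group being a much poorer leaving group, gives the heptaphenol bis-silyl ether F11. Buffered fluoride (HF·pyridine, pyridine/THF, under argon) then gives 30.

Step 10. Carbonyl addition to the aggregated sodium phenoxide may be slow, which would allow protonation of the aryllithium and return of the debrominated lower unit. The fallback protects the phenol; it sets out from 15 (and 13) and returns at 18. Allyl bromide and K2CO3 convert 15 into 2-(allyloxy)-3,4-bis(benzyloxy)benzaldehyde F12. Addition of 16 gives the allyl-protected diarylmethanol F13, and Pd(PPh3)4 with morpholine removes the allyl group under neutral conditions to give 18.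

Further compounds
F1 | step 13 | 1-[3,4-bis(benzyloxy)phenyl]ethanone oxime | CC(=NO)c1ccc(OCc2ccccc2)c(OCc2ccccc2)c1
F2 | step 13 | N-{1-[3,4-bis(benzyloxy)phenyl]ethenyl}acetamide | C=C(NC(C)=O)c1ccc(OCc2ccccc2)c(OCc2ccccc2)c1
F3 | step 13 | N-{7,8-bis(benzyloxy)-2-[3,4-bis(benzyloxy)phenyl]-4-Ar(L)-chroman-2-yl}acetamide (C4 as in 24; both C2 epimers) | c1ccccc1COc1ccc([C@H]2Oc3c(cc([C@H]4c5ccc(OCc6ccccc6)c(OCc6ccccc6)c5OC(NC(C)=O)(c5ccc(OCc6ccccc6)c(OCc6ccccc6)c5)C4)c(OCc4ccccc4)c3OCc3ccccc3)[C@@H](O[Si](C)(C)C(C)(C)C)[C@H]2O[Si](C)(C)C(C)(C)C)cc1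
F4 | step 16 | cyclic ethyl orthoformate of 27 (2-ethoxy-1,3-dioxolane across the 1,2-diol; phenol free) | c1ccccc1COc1ccc([C@H]2Oc3c(cc([C@@H](c5ccc(OCc6ccccc6)c(OCc6ccccc6)c5O)[C@H]7OC(OCC)O[C@H]7c5ccc(OCc6ccccc6)c(OCc6ccccc6)c5)c(OCc4ccccc4)c3OCc3ccccc3)[C@@H](O[Si](C)(C)C(C)(C)C)[C@H]2O[Si](C)(C)C(C)(C)C)cc1
F5 | step 16 | 3-O-formate of 28 | c1ccccc1COc1ccc([C@H]2Oc3c(cc([C@H]4c5ccc(OCc6ccccc6)c(OCc6ccccc6)c5O[C@H](c5ccc(OCc6ccccc6)c(OCc6ccccc6)c5)[C@@H]4OC=O)c(OCc4ccccc4)c3OCc3ccccc3)[C@@H](O[Si](C)(C)C(C)(C)C)[C@H]2O[Si](C)(C)C(C)(C)C)cc1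
F6 | step 6 | (2S,4S)-7,8-bis(benzyloxy)-2-[4-(benzyloxy)phenyl]-6-bromochroman-4-ol (2,4-cis) | c1ccccc1COc1ccc([C@H]2Oc3c(cc(Br)c(OCc4ccccc4)c3OCc3ccccc3)[C@@H](O)C2)cc1
F7 | step 6 | (2S)-7,8-bis(benzyloxy)-2-[4-(benzyloxy)phenyl]-6-bromo-2H-chromene | c1ccccc1COc1ccc([C@H]2Oc3c(cc(Br)c(OCc4ccccc4)c3OCc3ccccc3)C=C2)cc1
F8 | step 6 | 7,8-bis(benzyloxy)-2-[4-(benzyloxy)phenyl]-6-bromo-3-hydroxychroman-4-yl 3-chlorobenzoate (2,3-trans-3,4-trans; 2-aryl as in 7, 4-O cis to it) | c1ccccc1COc1ccc([C@H]2Oc3c(cc(Br)c(OCc4ccccc4)c3OCc3ccccc3)[C@@H](OC(=O)c3cccc(Cl)c3)[C@@H]2O)cc1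
F9 | step 6 | 7,8-bis(benzyloxy)-2-[4-(benzyloxy)phenyl]-6-bromo-3-oxochroman-4-yl 3-chlorobenzoate (2,4-cis) | c1ccccc1COc1ccc([C@H]2Oc3c(cc(Br)c(OCc4ccccc4)c3OCc3ccccc3)[C@@H](OC(=O)c3cccc(Cl)c3)C2=O)cc1
F10 | step 6 | 7,8-bis(benzyloxy)-2-[4-(benzyloxy)phenyl]-6-bromo-3-hydroxychroman-4-yl 3-chlorobenzoate (all-cis) | c1ccccc1COc1ccc([C@H]2Oc3c(cc(Br)c(OCc4ccccc4)c3OCc3ccccc3)[C@@H](OC(=O)c3cccc(Cl)c3)[C@H]2O)cc1
F11 | step 18 | lower 3,4-bis-O-(tert-butyldimethylsilyl) ether of 30 (all phenols free) | Oc1ccc([C@H]2Oc3c(cc([C@H]4c5ccc(O)c(O)c5O[C@H](c5ccc(O)c(O)c5)[C@@H]4O)c(O)c3O)[C@@H](O[Si](C)(C)C(C)(C)C)[C@H]2O[Si](C)(C)C(C)(C)C)cc1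
F12 | step 10 | 2-(allyloxy)-3,4-bis(benzyloxy)benzaldehyde | C=CCOc1c(C=O)ccc(OCc2ccccc2)c1OCc1ccccc1
F13 | step 10 | [2-(allyloxy)-3,4-bis(benzyloxy)phenyl][Ar(L)]methanol (both carbinol epimers) | c1ccccc1COc1ccc([C@H]2Oc3c(cc(C(O)c5ccc(OCc6ccccc6)c(OCc6ccccc6)c5OCC=C)c(OCc4ccccc4)c3OCc3ccccc3)[C@@H](O[Si](C)(C)C(C)(C)C)[C@H]2O[Si](C)(C)C(C)(C)C)cc1
A1 | alternative 1 | 2',3'-bis(benzyloxy)-4'-hydroxy-5'-(penta-O-benzyl-epimesquitol-4β-yl)acetophenone | CC(=O)c1cc([C@H]4c5ccc(OCc6ccccc6)c(OCc6ccccc6)c5O[C@H](c5ccc(OCc6ccccc6)c(OCc6ccccc6)c5)[C@@H]4OCc4ccccc4)c(O)c(OCc2ccccc2)c1OCc1ccccc1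
A2 | alternative 1 | 4-[3,4-bis(benzyloxy)-2,4-bis(trimethylsilyloxy)buta-1,3-dien-1-yl] derivative of penta-O-benzyl-epimesquitol (upper unit configured as in 30) | C[Si](C)(C)OC(OCc1ccccc1)=C(OCc1ccccc1)C(O[Si](C)(C)C)=C[C@H]4c5ccc(OCc6ccccc6)c(OCc6ccccc6)c5O[C@H](c5ccc(OCc6ccccc6)c(OCc6ccccc6)c5)[C@@H]4OCc4ccccc4
A3 | alternative 1 | but-3-yn-2-one | CC(=O)C#C
A4 | alternative 2 | 3-O-acetyl derivative of the protected target (lower 3,4-O-isopropylidene, five benzyl ethers, upper ring B bis-pivalate) | c1ccccc1COc1ccc([C@H]2Oc3c(cc([C@H]4c5ccc(OCc6ccccc6)c(OCc6ccccc6)c5O[C@H](c5ccc(OC(=O)C(C)(C)C)c(OC(=O)C(C)(C)C)c5)[C@@H]4OC(C)=O)c(OCc4ccccc4)c3OCc3ccccc3)[C@H]7OC(C)(C)O[C@@H]27)cc1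
A5 | alternative 2 | 2-[aryl(hydroxy)methyl]-3-aryl-2,3-dihydrobenzofuran precursor of A4 (side-chain carbinol and ring C–O carbon each of the configuration that two inversions convert into A4) | c1ccccc1COc1ccc([C@H]2Oc3c(cc([C@H]4c5ccc(OCc6ccccc6)c(OCc6ccccc6)c5O[C@@H]4[C@@H](O)c4ccc(OC(=O)C(C)(C)C)c(OC(=O)C(C)(C)C)c4)c(OCc4ccccc4)c3OCc3ccccc3)[C@H]7OC(C)(C)O[C@@H]27)cc1
A6 | alternative 3 | hepta-O-benzyl bis-O-silyl ether of the target (identical with 28) | c1ccccc1COc1ccc([C@H]2Oc3c(cc([C@H]4c5ccc(OCc6ccccc6)c(OCc6ccccc6)c5O[C@H](c5ccc(OCc6ccccc6)c(OCc6ccccc6)c5)[C@@H]4O)c(OCc4ccccc4)c3OCc3ccccc3)[C@@H](O[Si](C)(C)C(C)(C)C)[C@H]2O[Si](C)(C)C(C)(C)C)cc1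
A7 | alternative 3 | trans-epoxide precursor of A6: Ar(L)-substituted oxirane bearing the [3,4-bis(benzyloxy)phenyl][2,3-bis(benzyloxy)phenoxy]methyl group | c1ccccc1COc1ccc([C@H]2Oc3c(cc([C@@H]4O[C@H]4[C@@H](c5ccc(OCc6ccccc6)c(OCc6ccccc6)c5)Oc5cccc(OCc6ccccc6)c5OCc5ccccc5)c(OCc4ccccc4)c3OCc3ccccc3)[C@@H](O[Si](C)(C)C(C)(C)C)[C@H]2O[Si](C)(C)C(C)(C)C)cc1
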